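**Plan**

- Retrosynthetic cuts: the two 2-aminoimidazole rings go back to ring-bound carboxyl groups (one CH2 carbon plus a guanidine each), the two pyrrole amide C–N bonds are cut, and the CH2–N arms are traced to methyl esters. The cyclobutane is then opened at Cb–Cc by putting an NH back between these carbons, and the resulting pyrrolidine is split [3+2] into an azomethine ylide (glycine ester plus glyoxylate) and di-tert-butyl fumarate.
- Enabling feature: the cyclobutane is all-trans, Ca and Cd bear the imidazoles, and Cb and Cc bear the CH2N arms. The trans Cb–Cc bond is the bond left when the NH bridging C2 and C5 of an all-trans pyrrolidine-2,3,4,5-tetracarboxylate leaves as N2.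
- Forward order: imine, then pyrrolidine ring by silver-catalysed cycloaddition, C2 epimerisation, contraction to the cyclobutane, methyl esters to acylated aminomethyl arms, tert-butyl esters to bromoketones, and the two imidazole rings last.
- Stereochemistry: the absolute configuration is set at C3/C4 of the pyrrolidine (later Ca/Cd) by the chiral silver catalyst and is not touched again. The all-trans relation comes from thermodynamic epimerisation, and Cb/Cc keep their configuration through the biradical collapse.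

Key step: step 4

Assumption 1: the ligand enantiomer that delivers the (3R,4R) cycloadduct can be assigned by a test reaction.
Assumption 2: the Boc group of the protected aminoimidazoles is drawn on N1 (next to C5–H), the usual outcome; its position does not matter because it is removed in the last step.
Remark on stoichiometry: from step 5 on, every step acts on two equivalent sites of a C2-symmetric substrate, so two molecules of each partner or atom-adding reagent (azide donor, 11, CH2N2, HBr, 18) are taken up per molecule of substrate.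

**Step 1**
Reactants: 1 glycine methyl ester hydrochloride; 2 methyl glyoxylate (freshly distilled, monomeric)
Product: 3 methyl (E)-N-(2-methoxy-2-oxoethylidene)glycinate
Conditions: Et3N (1.0 equiv), MgSO4, CH2Cl2, 0 °C to rt; filter, concentrate, use at once
Reagents that add atoms: none
Why: Imine condensation of a primary amine with the very electrophilic glyoxylate aldehyde, driven by the drying agent; the 2-azaallyl product is symmetric, so imine–imine prototropy is degenerate and no stereocentre is formed.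

**Step 2**
Reactants: 3 methyl (E)-N-(2-methoxy-2-oxoethylidene)glycinate; 4 di-tert-butyl fumarate
Product: 5 3,4-di-tert-butyl 2,5-dimethyl (2S,3R,4R,5R)-pyrrolidine-2,3,4,5-tetracarboxylate (2,5-cis and 3,4-trans)
Conditions: AgOAc (5 mol%), DTBM-SEGPHOS (5.5 mol%, enantiomer giving 3R,4R), Et3N (10 mol%), toluene, −20 °C
Reagents that add atoms: none
Why: Catalytic asymmetric 1,3-dipolar cycloaddition of an N,O-chelated silver azomethine ylide, in which the W-shaped ylide gives the 2,5-cis relation, suprafacial addition to the E-alkene keeps 3,4-trans, and the chiral bisphosphine selects the enantiotopic fumarate face so that C3 and C4 are set as R,R.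

**Step 3**
Reactants: 5 3,4-di-tert-butyl 2,5-dimethyl (2S,3R,4R,5R)-pyrrolidine-2,3,4,5-tetracarboxylate
Product: 6 3,4-di-tert-butyl 2,5-dimethyl (2R,3R,4R,5R)-pyrrolidine-2,3,4,5-tetracarboxylate (all-trans)
Conditions: DBU (0.5 equiv), toluene, 60 °C
Reagents that add atoms: none
Why: Base-mediated epimerisation (enolisation and reprotonation) at C2, the α-amino methyl ester centre whose ester is cis to the C3 ester, should equilibrate to the all-trans isomer, which has no vicinal cis ester pair; the less acidic, already trans C3/C4 tert-butyl ester centres should stay as set in step 2.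

**Step 4**
Reactants: 6 3,4-di-tert-butyl 2,5-dimethyl (2R,3R,4R,5R)-pyrrolidine-2,3,4,5-tetracarboxylate
Product: 8 1,2-di-tert-butyl 3,4-dimethyl (1S,2S,3R,4R)-cyclobutane-1,2,3,4-tetracarboxylate (all-trans), via 1,1-diazene 7 (not isolated)
Conditions: PhI(OH)OTs (2.5 equiv), H2NCO2NH4 (8 equiv), CF3CH2OH, 80 °C
Reagents that add atoms: none
Why: Ammonia released from the carbamate is oxidised by the trivalent-iodine reagent to an electrophilic iodonitrene that transfers NH to the ring nitrogen; the 1,1-diazene 7 then loses N2 to a singlet 1,4-biradical whose termini C2 and C5 are each stabilised by a methyl ester, and radical–radical recombination forms the Cb–Cc bond. The closest known reaction type is the iodonitrene-mediated stereoretentive contraction of substituted NH-pyrrolidines to cyclobutanes, itself a one-flask version of the oxidative deamination of N-aminopyrrolidines. The four-membered ring closes by direct coupling of the two termini of the tethered 1,4-biradical (five-to-four ring contraction), not by addition to a π bond. Cb and Cc inherit their configuration from C2 and C5 of 6 with retention, because collapse of the singlet biradical should be faster than rotation about C2–C3 and C4–C5, while the untouched C3/C4 centres (Ca/Cd) carry the absolute configuration. The step needs ring closure to outrun C3–C4 scission to two molecules of tert-butyl methyl fumarate and needs retention at both termini; the 2,5-trans relation fixed in step 3 provides the geometry for this, and because the all-trans tetraester is also the thermodynamic isomer, any leakage at the ester-bearing Cb/Cc could be corrected by base equilibration.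

**Step 5**
Reactants: 8 1,2-di-tert-butyl 3,4-dimethyl (1S,2S,3R,4R)-cyclobutane-1,2,3,4-tetracarboxylate
Product: 9 di-tert-butyl (1S,2S,3R,4R)-3,4-bis(hydroxymethyl)cyclobutane-1,2-dicarboxylate
Conditions: LiBH4 (4 equiv), THF, 0 °C to rt; aq NH4Cl
Reagents that add atoms: none
Why: Chemoselective hydride reduction of esters, in which LiBH4 reduces methyl esters but leaves hindered tert-butyl esters; no ring stereocentre is involved, and the trans relation of each CH2OH to its vicinal ester disfavours lactonisation.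

**Step 6**
Reactants: 9 di-tert-butyl (1S,2S,3R,4R)-3,4-bis(hydroxymethyl)cyclobutane-1,2-dicarboxylate
Product: 10 di-tert-butyl (1S,2S,3R,4R)-3,4-bis(azidomethyl)cyclobutane-1,2-dicarboxylate
Conditions: PPh3, DIAD, (PhO)2P(O)N3, THF, 0 °C to rt
Reagents that add atoms: diphenylphosphoryl azide, [N-]=[N+]=NP(=O)(Oc1ccccc1)Oc1ccccc1
Why: Mitsunobu azidation of primary alcohols (SN2 at CH2, no stereocentre affected); closure to a cyclic ether would need a strained trans-fused bicycle and should not compete.

**Step 7**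
Reactants: 10 di-tert-butyl (1S,2S,3R,4R)-3,4-bis(azidomethyl)cyclobutane-1,2-dicarboxylate; 11 4-bromo-2-(trichloroacetyl)-1H-pyrrole (3 equiv, two molecules are incorporated)
Product: 13 di-tert-butyl (1S,2S,3R,4R)-3,4-bis{[(4-bromo-1H-pyrrole-2-carbonyl)amino]methyl}cyclobutane-1,2-dicarboxylate, via diamine 12 (not isolated)
Conditions: H2 (1 atm), 10% Pd/C, MeOH, rt; filter, concentrate; then 11 (3 equiv), iPr2NEt (3 equiv), MeCN, rt
Reagents that add atoms: 4-bromo-2-(trichloroacetyl)-1H-pyrrole (11, the second molecule that is incorporated), O=C(c1cc(Br)c[nH]1)C(Cl)(Cl)Cl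
Why: Catalytic hydrogenation of the two alkyl azides to primary amines, followed by haloform-type acyl transfer in which each amine of 12 takes one 4-bromopyrrole-2-carbonyl group from its own molecule of 11 with loss of CHCl3 while the pyrrole N–H stays untouched; the aryl bromide enters only after the palladium catalyst has been filtered off, so hydrodebromination cannot occur.

**Step 8**
Reactants: 13 di-tert-butyl (1S,2S,3R,4R)-3,4-bis{[(4-bromo-1H-pyrrole-2-carbonyl)amino]methyl}cyclobutane-1,2-dicarboxylate
Product: 14 (1S,2S,3R,4R)-3,4-bis{[(4-bromo-1H-pyrrole-2-carbonyl)amino]methyl}cyclobutane-1,2-dicarboxylic acid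
Conditions: CF3CO2H/CH2Cl2 (1:1), rt
Reagents that add atoms: none
Why: Acidolysis of tert-butyl esters with loss of isobutene; the secondary amides and the electron-poor bromopyrroles are stable to CF3CO2H.

**Step 9**
Reactants: 14 (1S,2S,3R,4R)-3,4-bis{[(4-bromo-1H-pyrrole-2-carbonyl)amino]methyl}cyclobutane-1,2-dicarboxylic acid
Product: 17 N,N'-{[(1R,2R,3S,4S)-3,4-bis(bromoacetyl)cyclobutane-1,2-diyl]bis(methylene)}bis(4-bromo-1H-pyrrole-2-carboxamide), via bis(isobutyl carbonic anhydride) 15 (not isolated), via bis(diazoketone) 16 (not isolated)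
Conditions: iBuOCOCl, N-methylmorpholine, THF, −15 °C; CH2N2, Et2O, −15 to 0 °C; 48% aq HBr, 0 °C
Reagents that add atoms: diazomethane, C=[N+]=[N-]; hydrogen bromide, Br
Why: Mixed carbonic anhydride activation and acylation of diazomethane (first stage of an Arndt–Eistert sequence), then hydrobromination of the α-diazoketone with loss of N2, a one-flask route to bromomethyl ketones that tolerates amide N–H groups; the ring α-centres already sit in the thermodynamic all-trans arrangement.

**Step 10**
Reactants: 17 N,N'-{[(1R,2R,3S,4S)-3,4-bis(bromoacetyl)cyclobutane-1,2-diyl]bis(methylene)}bis(4-bromo-1H-pyrrole-2-carboxamide); 18 N-Boc-guanidine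
Product: 19 di-tert-butyl 4,4'-[(1S,2S,3R,4R)-3,4-bis{[(4-bromo-1H-pyrrole-2-carbonyl)amino]methyl}cyclobutane-1,2-diyl]bis(2-amino-1H-imidazole-1-carboxylate)
Conditions: 18 (6 equiv), DMF, rt; aq NaHCO3 work-up
Reagents that add atoms: none
Why: α-Haloketone–guanidine cyclocondensation (the imidazole counterpart of the Hantzsch thiazole synthesis), in which N-alkylation of Boc-guanidine and cyclodehydration give the Boc-protected 2-aminoimidazole while excess reagent takes up HBr; the trans disposition of the two ketone arms disfavours intramolecular aldol closure.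

**Step 11**
Reactants: 19 di-tert-butyl 4,4'-[(1S,2S,3R,4R)-3,4-bis{[(4-bromo-1H-pyrrole-2-carbonyl)amino]methyl}cyclobutane-1,2-diyl]bis(2-amino-1H-imidazole-1-carboxylate)
Product: 20 sceptrin
Conditions: CF3CO2H/CH2Cl2 (1:1), rt; reverse-phase chromatography (bis-trifluoroacetate); free base with aq NH3
Reagents that add atoms: none
Why: Acidolytic cleavage of the imidazole N-Boc carbamates (loss of isobutene and CO2) should release both 2-aminoimidazoles without touching the amides, the aryl bromides or the four ring stereocentres.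

**Compound list**

1 | glycine methyl ester hydrochloride | Cl.NCC(=O)OC | starting material
2 | methyl glyoxylate | O=CC(=O)OC | starting material
3 | methyl (E)-N-(2-methoxy-2-oxoethylidene)glycinate | COC(=O)/C=N/CC(=O)OC | intermediate
4 | di-tert-butyl fumarate | CC(C)(C)OC(=O)/C=C/C(=O)OC(C)(C)C | starting material
5 | 3,4-di-tert-butyl 2,5-dimethyl (2S,3R,4R,5R)-pyrrolidine-2,3,4,5-tetracarboxylate | N1[C@H](C(=O)OC)[C@H](C(=O)OC(C)(C)C)[C@@H](C(=O)OC(C)(C)C)[C@@H]1C(=O)OC | intermediate
6 | 3,4-di-tert-butyl 2,5-dimethyl (2R,3R,4R,5R)-pyrrolidine-2,3,4,5-tetracarboxylate | N1[C@@H](C(=O)OC)[C@H](C(=O)OC(C)(C)C)[C@@H](C(=O)OC(C)(C)C)[C@@H]1C(=O)OC | intermediate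
7 | 1,1-diazene (N-nitrene) of 6: 3,4-di-tert-butyl 2,5-dimethyl (2R,3R,4R,5R)-1-azanidylidenepyrrolidin-1-ium-2,3,4,5-tetracarboxylate | [N-]=[N+]1[C@@H](C(=O)OC)[C@H](C(=O)OC(C)(C)C)[C@@H](C(=O)OC(C)(C)C)[C@@H]1C(=O)OC | intermediate
8 | 1,2-di-tert-butyl 3,4-dimethyl (1S,2S,3R,4R)-cyclobutane-1,2,3,4-tetracarboxylate | CC(C)(C)OC(=O)[C@H]1[C@H](C(=O)OC)[C@@H](C(=O)OC)[C@@H]1C(=O)OC(C)(C)C | intermediate
9 | di-tert-butyl (1S,2S,3R,4R)-3,4-bis(hydroxymethyl)cyclobutane-1,2-dicarboxylate | CC(C)(C)OC(=O)[C@H]1[C@H](CO)[C@@H](CO)[C@@H]1C(=O)OC(C)(C)C | intermediate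
10 | di-tert-butyl (1S,2S,3R,4R)-3,4-bis(azidomethyl)cyclobutane-1,2-dicarboxylate | CC(C)(C)OC(=O)[C@H]1[C@H](CN=[N+]=[N-])[C@@H](CN=[N+]=[N-])[C@@H]1C(=O)OC(C)(C)C | intermediate
11 | 4-bromo-2-(trichloroacetyl)-1H-pyrrole | O=C(c1cc(Br)c[nH]1)C(Cl)(Cl)Cl | starting material
12 | di-tert-butyl (1S,2S,3R,4R)-3,4-bis(aminomethyl)cyclobutane-1,2-dicarboxylate | CC(C)(C)OC(=O)[C@H]1[C@H](CN)[C@@H](CN)[C@@H]1C(=O)OC(C)(C)C | intermediate
13 | di-tert-butyl (1S,2S,3R,4R)-3,4-bis{[(4-bromo-1H-pyrrole-2-carbonyl)amino]methyl}cyclobutane-1,2-dicarboxylate | CC(C)(C)OC(=O)[C@H]1[C@H](CNC(=O)c2cc(Br)c[nH]2)[C@@H](CNC(=O)c2cc(Br)c[nH]2)[C@@H]1C(=O)OC(C)(C)C | intermediate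
14 | (1S,2S,3R,4R)-3,4-bis{[(4-bromo-1H-pyrrole-2-carbonyl)amino]methyl}cyclobutane-1,2-dicarboxylic acid | OC(=O)[C@H]1[C@H](CNC(=O)c2cc(Br)c[nH]2)[C@@H](CNC(=O)c2cc(Br)c[nH]2)[C@@H]1C(=O)O | intermediate
15 | bis(isobutyl carbonic anhydride) of 14 | CC(C)COC(=O)OC(=O)[C@H]1[C@H](CNC(=O)c2cc(Br)c[nH]2)[C@@H](CNC(=O)c2cc(Br)c[nH]2)[C@@H]1C(=O)OC(=O)OCC(C)C | intermediate
16 | N,N'-{[(1R,2R,3S,4S)-3,4-bis(diazoacetyl)cyclobutane-1,2-diyl]bis(methylene)}bis(4-bromo-1H-pyrrole-2-carboxamide) | [N-]=[N+]=CC(=O)[C@H]1[C@H](CNC(=O)c2cc(Br)c[nH]2)[C@@H](CNC(=O)c2cc(Br)c[nH]2)[C@@H]1C(=O)C=[N+]=[N-] | intermediate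
17 | N,N'-{[(1R,2R,3S,4S)-3,4-bis(bromoacetyl)cyclobutane-1,2-diyl]bis(methylene)}bis(4-bromo-1H-pyrrole-2-carboxamide) | BrCC(=O)[C@H]1[C@H](CNC(=O)c2cc(Br)c[nH]2)[C@@H](CNC(=O)c2cc(Br)c[nH]2)[C@@H]1C(=O)CBr | intermediate
18 | N-Boc-guanidine (tert-butyl N-carbamimidoylcarbamate) | CC(C)(C)OC(=O)NC(N)=N | starting material
19 | di-tert-butyl 4,4'-[(1S,2S,3R,4R)-3,4-bis{[(4-bromo-1H-pyrrole-2-carbonyl)amino]methyl}cyclobutane-1,2-diyl]bis(2-amino-1H-imidazole-1-carboxylate) | CC(C)(C)OC(=O)n1cc(nc1N)[C@H]2[C@H](CNC(=O)c3cc(Br)c[nH]3)[C@@H](CNC(=O)c3cc(Br)c[nH]3)[C@@H]2c2cn(C(=O)OC(C)(C)C)c(N)n2 | intermediate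
20 | sceptrin, N,N'-{[(1R,2R,3S,4S)-3,4-bis(2-amino-1H-imidazol-5-yl)cyclobutane-1,2-diyl]bis(methylene)}bis(4-bromo-1H-pyrrole-2-carboxamide) | Nc1ncc([C@H]2[C@H](CNC(=O)c3cc(Br)c[nH]3)[C@@H](CNC(=O)c3cc(Br)c[nH]3)[C@@H]2c2cnc(N)[nH]2)[nH]1 | target

**Step count and risks**

Total step count: 11. Longest linear sequence: 11 steps, from glycine methyl ester hydrochloride; the route is fully linear.

Steps most likely to fail:

1. Step 4. The trivalent-iodine oxidant may dehydrogenate the electron-poor α-amino diester instead of aminating the weakly nucleophilic nitrogen. The ester-stabilised 1,4-biradical may also fragment across C3–C4 or close without full retention. The fallback uses the classical oxidative deamination of an N-aminopyrrolidine and keeps the oxidant away from the free amine. Setting out from 6, nitrosation with tBuONO in CH2Cl2 should give 3,4-di-tert-butyl 2,5-dimethyl (2R,3R,4R,5R)-1-nitrosopyrrolidine-2,3,4,5-tetracarboxylate F1. Zn dust in AcOH at 0 °C should reduce this to 3,4-di-tert-butyl 2,5-dimethyl (2R,3R,4R,5R)-1-aminopyrrolidine-2,3,4,5-tetracarboxylate F2. Oxidation of this hydrazine with HgO in Et2O should generate the same 1,1-diazene 7, which loses N2 and closes, so the sequence rejoins the route at 8.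

2. Step 2. The ester-only imine may oligomerise or hydrolyse before it is metallated, and the small symmetric ylide may be poorly differentiated by the chiral silver complex, giving low facial selectivity. The fallback replaces asymmetric catalysis by resolution. From 3 and 4, AgOAc (10 mol%), PPh3 and Et3N in toluene at rt should give the cycloadduct as the racemate, that is 5 together with its antipode 3,4-di-tert-butyl 2,5-dimethyl (2R,3S,4S,5S)-pyrrolidine-2,3,4,5-tetracarboxylate F3. DBU as in step 3 should then give 6 together with its antipode 3,4-di-tert-butyl 2,5-dimethyl (2S,3S,4S,5S)-pyrrolidine-2,3,4,5-tetracarboxylate F4. Preparative supercritical-fluid chromatography on an immobilised amylose tris(3,5-dimethylphenylcarbamate) phase should separate the two, and the route is rejoined at 6.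

3. Step 9. Activation of the diacid may be incomplete or unselective in the presence of two secondary amides and two pyrrole N–H groups; unactivated acid would be methylated by CH2N2, and the polar diacid may dissolve poorly. The fallback builds the halomethyl ketone from a methyl ketone instead of by diazomethane homologation. Setting out from 14, coupling with MeNHOMe·HCl (EDC·HCl, HOBt, iPr2NEt, DMF) should give N,N'-{[(1R,2R,3S,4S)-3,4-bis[methoxy(methyl)carbamoyl]cyclobutane-1,2-diyl]bis(methylene)}bis(4-bromo-1H-pyrrole-2-carboxamide) F5. Excess MeMgBr in THF at −20 to 0 °C should convert it to N,N'-{[(1R,2R,3S,4S)-3,4-diacetylcyclobutane-1,2-diyl]bis(methylene)}bis(4-bromo-1H-pyrrole-2-carboxamide) F6. α-Chlorination of the methyl groups with BnNMe3 ICl2 in ClCH2CH2Cl/MeOH at 60 °C should give N,N'-{[(1R,2R,3S,4S)-3,4-bis(chloroacetyl)cyclobutane-1,2-diyl]bis(methylene)}bis(4-bromo-1H-pyrrole-2-carboxamide) F7. Condensation with 18 and NaI in DMF (Finkelstein activation in the flask) then rejoins the route at 19.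

**Further compounds**

F1 | step 4 | 3,4-di-tert-butyl 2,5-dimethyl (2R,3R,4R,5R)-1-nitrosopyrrolidine-2,3,4,5-tetracarboxylate | O=NN1[C@@H](C(=O)OC)[C@H](C(=O)OC(C)(C)C)[C@@H](C(=O)OC(C)(C)C)[C@@H]1C(=O)OC
F2 | step 4 | 3,4-di-tert-butyl 2,5-dimethyl (2R,3R,4R,5R)-1-aminopyrrolidine-2,3,4,5-tetracarboxylate | NN1[C@@H](C(=O)OC)[C@H](C(=O)OC(C)(C)C)[C@@H](C(=O)OC(C)(C)C)[C@@H]1C(=O)OC
F3 | step 2 | 3,4-di-tert-butyl 2,5-dimethyl (2R,3S,4S,5S)-pyrrolidine-2,3,4,5-tetracarboxylate (antipode of 5) | N1[C@@H](C(=O)OC)[C@@H](C(=O)OC(C)(C)C)[C@H](C(=O)OC(C)(C)C)[C@H]1C(=O)OC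
F4 | step 2 | 3,4-di-tert-butyl 2,5-dimethyl (2S,3S,4S,5S)-pyrrolidine-2,3,4,5-tetracarboxylate (antipode of 6) | N1[C@H](C(=O)OC)[C@@H](C(=O)OC(C)(C)C)[C@H](C(=O)OC(C)(C)C)[C@H]1C(=O)OC
F5 | step 9 | N,N'-{[(1R,2R,3S,4S)-3,4-bis[methoxy(methyl)carbamoyl]cyclobutane-1,2-diyl]bis(methylene)}bis(4-bromo-1H-pyrrole-2-carboxamide) | CON(C)C(=O)[C@H]1[C@H](CNC(=O)c2cc(Br)c[nH]2)[C@@H](CNC(=O)c2cc(Br)c[nH]2)[C@@H]1C(=O)N(C)OC
F6 | step 9 | N,N'-{[(1R,2R,3S,4S)-3,4-diacetylcyclobutane-1,2-diyl]bis(methylene)}bis(4-bromo-1H-pyrrole-2-carboxamide) | CC(=O)[C@H]1[C@H](CNC(=O)c2cc(Br)c[nH]2)[C@@H](CNC(=O)c2cc(Br)c[nH]2)[C@@H]1C(=O)C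
F7 | step 9 | N,N'-{[(1R,2R,3S,4S)-3,4-bis(chloroacetyl)cyclobutane-1,2-diyl]bis(methylene)}bis(4-bromo-1H-pyrrole-2-carboxamide) | ClCC(=O)[C@H]1[C@H](CNC(=O)c2cc(Br)c[nH]2)[C@@H](CNC(=O)c2cc(Br)c[nH]2)[C@@H]1C(=O)CCl
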